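**Strategy.** The furofuran is disconnected at the C8′–C7′ bond of ring B. Because C8 carries no hydrogen and the benzylic ether C7′–H lies 1,5 to C8′ across C9 and the ring B oxygen, a rhodium carbenoid generated at C8′ of a ring A lactone is directed to that bond. One operation closes ring B, enforces the cis ring fusion and sets C8′ and C7′ (aryl endo). The precursor is the (4S,5R) α-diazo-γ-butyrolactone 15, with the C7 aryl cis to a silylated C8 oxygen and a C9–O–CH2Ar arm. C8 comes from a tartrate-controlled epoxidation, C7 from an invertive lactonisation, and the C9′ carbonyl is reduced away afterwards.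

Key step: step 9

Remarks: lignan numbering is used (ring A = C7–O–C9′–C8′–C8, ring B = C8′–C7′–O–C9–C8); Ar = 4-benzyloxy-3-methoxyphenyl; 4-benzyloxy-3-methoxybenzyl alcohol (10) is assumed to be purchasable. The target is (7R,8S,7′R,8′R), with the C7 aryl exo and the C7′ aryl endo.

**Step 1**
Reactants: 1 O-benzylvanillin (4-benzyloxy-3-methoxybenzaldehyde); 2 dimethyl succinate
Product: 3 (E)-4-(4-benzyloxy-3-methoxyphenyl)-3-(methoxycarbonyl)but-3-enoic acid
Conditions: NaOMe, MeOH, reflux; then aq HCl
Reagents that add atoms: none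
Why: Stobbe condensation, in which the succinate enolate adds to the aldehyde and lactonisation followed by base-induced ring opening delivers the half-ester, expected mainly as the E isomer (aryl trans to CO2Me).

**Step 2**
Reactants: 3 (E)-half-ester
Product: 5 (E)-4-(4-benzyloxy-3-methoxybenzylidene)dihydrofuran-2(3H)-one, via hydroxy acid 4 (not isolated)
Conditions: LiBHEt3 (3.3 equiv), THF, −78 → 0 °C; then 2 M HCl, rt
Reagents that add atoms: none
Why: Chemoselective hydride reduction of a half-ester: the lithium carboxylate is inert while the ester is reduced at the carbonyl to the allylic alcohol, and acid work-up closes the γ-lactone without touching the alkene geometry.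

**Step 3**
Reactants: 5 (E)-arylidene lactone
Product: 6 (E)-4-(4-benzyloxy-3-methoxyphenyl)-3-(hydroxymethyl)-1-(pyrrolidin-1-yl)but-3-en-1-one
Conditions: pyrrolidine, AlMe3, CH2Cl2, 0 °C → rt; aq Rochelle salt
Reagents that add atoms: pyrrolidine, C1CCNC1
Why: Aluminium amide (Weinreb-type) aminolysis opens the lactone irreversibly under non-basic conditions, freeing the allylic alcohol needed for directed epoxidation and installing an amide oxygen as the later internal nucleophile.

**Step 4**
Reactants: 6 (E)-hydroxy amide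
Product: 9 (4S,5R)-5-(4-benzyloxy-3-methoxyphenyl)-4-hydroxy-4-(hydroxymethyl)dihydrofuran-2(3H)-one, via epoxy amide 7 (not isolated), via iminium ether 8 (not isolated)
Conditions: Ti(OiPr)4 (10 mol %), L-(+)-DIPT (12 mol %), t-BuOOH, 4 Å MS, CH2Cl2, −20 °C; then 10% aq citric acid, THF, 0 °C → rt
Reagents that add atoms: tert-butyl hydroperoxide, CC(C)(C)OO; water, O
Why: Katsuki–Sharpless epoxidation of the (E)-2,3-disubstituted allylic alcohol with L-(+)-tartrate should give the (7S,8S) epoxide 7 (reagent control, fixing C8), after which the amide oxygen opens the acid-activated benzylic epoxide at C7 anti to the C7–O bond (inversion, C7 becomes R) to iminium ether 8, whose hydrolysis releases pyrrolidine and leaves the aryl cis to the C8 hydroxyl.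

**Step 5**
Reactants: 10 4-benzyloxy-3-methoxybenzyl alcohol
Product: 11 4-benzyloxy-3-methoxybenzyl bromide
Conditions: PBr3, Et2O, 0 °C; used crude at once
Reagents that add atoms: phosphorus tribromide, BrP(Br)Br
Why: Standard conversion of an electron-rich benzylic alcohol into its bromide through the phosphite ester; the labile bromide is not stored.

**Step 6**
Reactants: 9 lactone diol; 11 benzylic bromide
Product: 12 (4S,5R)-5-(4-benzyloxy-3-methoxyphenyl)-4-{[(4-benzyloxy-3-methoxyphenyl)methoxy]methyl}-4-hydroxydihydrofuran-2(3H)-one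
Conditions: Ag2O, 4 Å MS, CH2Cl2, rt, dark
Reagents that add atoms: none
Why: Silver oxide-mediated Williamson-type etherification is selective for the primary C9 hydroxyl over the hindered tertiary C8 hydroxyl and avoids free alkoxides, which could trigger translactonisation or retro-aldol cleavage of the β-hydroxy lactone.

**Step 7**
Reactants: 12 tertiary alcohol
Product: 13 (4S,5R)-5-(4-benzyloxy-3-methoxyphenyl)-4-{[(4-benzyloxy-3-methoxyphenyl)methoxy]methyl}-4-(tert-butyldimethylsilyloxy)dihydrofuran-2(3H)-one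
Conditions: TBSOTf, 2,6-lutidine, CH2Cl2, 0 °C → rt
Reagents that add atoms: tert-butyldimethylsilyl triflate, CC(C)(C)[Si](C)(C)OS(=O)(=O)C(F)(F)F
Why: Silyl triflate silylation of a tertiary alcohol caps the C8 oxygen, so that no hydroxyl can fragment or shift next to the later carbenoid.

**Step 8**
Reactants: 13 silyl ether lactone
Product: 15 (4S,5R)-5-(4-benzyloxy-3-methoxyphenyl)-4-{[(4-benzyloxy-3-methoxyphenyl)methoxy]methyl}-4-(tert-butyldimethylsilyloxy)-3-diazodihydrofuran-2(3H)-one, via trifluoroacetyl lactone 14 (not isolated)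
Conditions: LiHMDS (1.2 equiv), THF, −78 °C; CF3CO2CH2CF3, −78 °C; aq NH4Cl; then 4-AcNHC6H4SO2N3, Et3N, H2O, MeCN, rt
Reagents that add atoms: 4-acetamidobenzenesulfonyl azide, CC(=O)Nc1ccc(cc1)S(=O)(=O)N=[N+]=[N-]
Why: Detrifluoroacetylative (Regitz-type) diazo transfer: the lactone enolate is trapped at −78 °C as the activated trifluoroacetyl compound 14, which accepts the diazo group from the sulfonyl azide and loses the acyl group as the N-acyl sulfonamide; neither stereocentre is touched.

**Step 9 (key step)**
Reactants: 15 α-diazo lactone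
Product: 16 (7R,8S,7′R,8′R) cis-fused furofuranone: 4,4′-di-O-benzyl-8-(tert-butyldimethylsilyloxy)-3,3′-dimethoxy-7′,9-epoxylignano-9′,7-lactone, C7 aryl exo, C7′ aryl endo
Conditions: 15 added over 4 h to Rh2(OAc)4 (2 mol %), CH2Cl2, reflux
Reagents that add atoms: none
Why: Rh2(OAc)4 binds the diazo carbon, N2 leaves, and the electrophilic carbenoid at C8′ inserts into the C7′–H bond of the ether arm through a concerted three-centre transition state that forms C8′–C7′ and releases the catalyst. This is the known Rh2(OAc)4-catalysed 1,5 C–H insertion of α-diazo-γ-butyrolactones into benzylic ether C–H bonds; only the C8 silyloxy group is new to the substrate. Ring B closes as a five-membered ring by 1,5-insertion (C8′, C8, C9, O, C7′), the mode preferred by carbenoids because the ordered transition state then has six centres including the migrating hydrogen. C8′ is set by the tether: the arm is anchored on C8 and reaches the carbenoid only from its own face, so the transferred hydrogen ends up cis to the C8 oxygen and the rings are cis fused. C7′ is set kinetically with retention at carbon: the dirhodium core sits on the outer edge of ring A, so the C7′ substituent pointing toward the carboxylate wall should be hydrogen and the aryl folds over ring A, the concave (endo) face. Site selectivity rests on C8 having no hydrogen (no 1,2-hydride shift), the 1,5 distance and activation of C7′–H by both the ether oxygen and the electron-rich aryl; aromatic cycloaddition and 1,2-migration of a C8 substituent are the competitors, held back by acetate ligands, dilution and slow addition.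

**Step 10**
Reactants: 16 furofuranone
Product: 17 (7R,8S,7′R,8′R) diol: ring B tetrahydrofuran bearing the C7′ aryl, a C8′ hydroxymethyl (C9′), the C8 silyloxy group and a C8 aryl(hydroxy)methyl group (C7)
Conditions: LiAlH4, THF, 0 °C; Na2SO4·10H2O quench
Reagents that add atoms: none
Why: Hydride reduction of the lactone to the diol under basic conditions, which spare the acid-labile endo aryl ether at C7′ that a Lewis-acid lactol reduction would put at risk; any silyl migration is harmless because the silyl group is removed next.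

**Step 11**
Reactants: 17 silyl diol
Product: 18 (7R,8S,7′R,8′R) triol (C7–OH, C8–OH, C9′–OH)
Conditions: Bu4NF, THF, rt → 40 °C; aq NH4Cl
Reagents that add atoms: none
Why: Fluoride cleavage of the tertiary silyl ether, neutral to basic and therefore safe for both benzylic ethers.

**Step 12**
Reactants: 18 triol
Product: 20 (7R,8S,7′R,8′R)-4,4′-bis(benzyloxy)-3,3′-dimethoxy-7,9′:7′,9-diepoxylignan-8-ol, via primary mesylate 19 (not isolated)
Conditions: MsCl (1.1 equiv), pyridine, CH2Cl2, 0 °C → rt
Reagents that add atoms: none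
Why: Selective sulfonylation of the primary C9′ hydroxyl followed by 5-exo-tet Williamson closure by the C7 hydroxyl forms ring A at a primary carbon, so C7 keeps its configuration, and the tertiary C8 hydroxyl could only form a strained oxetane.

**Step 13**
Reactants: 20 dibenzyl ether
Product: 21 target, (7R,8S,7′R,8′R)-3,3′-dimethoxy-7,9′:7′,9-diepoxylignane-4,4′,8-triol
Conditions: H2 (1 atm), 10% Pd/C, EtOAc–EtOH, rt, stopped after uptake of 2 equiv
Reagents that add atoms: none
Why: Catalytic hydrogenolysis cleaves aryl benzyl ethers much faster than the dialkyl benzylic C7–O and C7′–O bonds of the furofuran, so controlled uptake should free both phenols only.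

**Compound list**
1 | O-benzylvanillin (4-benzyloxy-3-methoxybenzaldehyde) | COc1cc(C=O)ccc1OCc1ccccc1 | starting material
2 | dimethyl succinate | COC(=O)CCC(=O)OC | starting material
3 | (E)-4-(4-benzyloxy-3-methoxyphenyl)-3-(methoxycarbonyl)but-3-enoic acid | OC(=O)C/C(=C\c1ccc(OCc2ccccc2)c(OC)c1)C(=O)OC | intermediate
4 | (E)-4-(4-benzyloxy-3-methoxyphenyl)-3-(hydroxymethyl)but-3-enoic acid | OC(=O)C/C(=C\c1ccc(OCc2ccccc2)c(OC)c1)CO | intermediate (not isolated)
5 | (E)-4-(4-benzyloxy-3-methoxybenzylidene)dihydrofuran-2(3H)-one | O=C1C/C(=C\c2ccc(OCc3ccccc3)c(OC)c2)CO1 | intermediate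
6 | (E)-4-(4-benzyloxy-3-methoxyphenyl)-3-(hydroxymethyl)-1-(pyrrolidin-1-yl)but-3-en-1-one | O=C(C/C(=C\c1ccc(OCc2ccccc2)c(OC)c1)CO)N1CCCC1 | intermediate
7 | 2-[(2S,3S)-3-(4-benzyloxy-3-methoxyphenyl)-2-(hydroxymethyl)oxiran-2-yl]-1-(pyrrolidin-1-yl)ethan-1-one | O=C(C[C@@]1(CO)O[C@H]1c1ccc(OCc2ccccc2)c(OC)c1)N1CCCC1 | intermediate (not isolated)
8 | 1-[(4S,5R)-5-(4-benzyloxy-3-methoxyphenyl)-4-hydroxy-4-(hydroxymethyl)dihydrofuran-2(3H)-ylidene]pyrrolidinium (cyclic iminium ether, citrate counter-ion) | COc1cc(ccc1OCc1ccccc1)[C@H]2OC(=[N+]3CCCC3)C[C@]2(O)CO | intermediate (not isolated)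
9 | (4S,5R)-5-(4-benzyloxy-3-methoxyphenyl)-4-hydroxy-4-(hydroxymethyl)dihydrofuran-2(3H)-one (aryl cis to OH) | COc1cc(ccc1OCc1ccccc1)[C@H]2OC(=O)C[C@]2(O)CO | intermediate
10 | 4-benzyloxy-3-methoxybenzyl alcohol | OCc1ccc(OCc2ccccc2)c(OC)c1 | starting material
11 | 4-benzyloxy-3-methoxybenzyl bromide | BrCc1ccc(OCc2ccccc2)c(OC)c1 | intermediate
12 | (4S,5R)-5-(4-benzyloxy-3-methoxyphenyl)-4-{[(4-benzyloxy-3-methoxyphenyl)methoxy]methyl}-4-hydroxydihydrofuran-2(3H)-one | COc1cc(ccc1OCc1ccccc1)[C@H]2OC(=O)C[C@]2(O)COCc1ccc(OCc3ccccc3)c(OC)c1 | intermediate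
13 | (4S,5R)-4-(tert-butyldimethylsilyloxy) ether of 12 | COc1cc(ccc1OCc1ccccc1)[C@H]2OC(=O)C[C@]2(O[Si](C)(C)C(C)(C)C)COCc1ccc(OCc3ccccc3)c(OC)c1 | intermediate
14 | 3-(trifluoroacetyl) derivative of 13 (C8′ epimers and enol) | COc1cc(ccc1OCc1ccccc1)[C@H]2OC(=O)C(C(=O)C(F)(F)F)[C@]2(O[Si](C)(C)C(C)(C)C)COCc1ccc(OCc3ccccc3)c(OC)c1 | intermediate (not isolated)
15 | (4S,5R)-5-(4-benzyloxy-3-methoxyphenyl)-4-{[(4-benzyloxy-3-methoxyphenyl)methoxy]methyl}-4-(tert-butyldimethylsilyloxy)-3-diazodihydrofuran-2(3H)-one | COc1cc(ccc1OCc1ccccc1)[C@H]2OC(=O)C(=[N+]=[N-])[C@]2(O[Si](C)(C)C(C)(C)C)COCc1ccc(OCc3ccccc3)c(OC)c1 | intermediate (key-step precursor)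
16 | (7R,8S,7′R,8′R) cis-fused furofuranone, C7 aryl exo, C7′ aryl endo, C8 OTBS, C9′ carbonyl | COc1cc(ccc1OCc1ccccc1)[C@H]2OC(=O)[C@@H]3[C@H](c4ccc(OCc5ccccc5)c(OC)c4)OC[C@]23O[Si](C)(C)C(C)(C)C | intermediate (key-step product)
17 | (7R,8S,7′R,8′R) diol: C7–OH and C9′–OH, C8 OTBS, ring B intact | COc1cc(ccc1OCc1ccccc1)[C@@H](O)[C@@]1(O[Si](C)(C)C(C)(C)C)CO[C@@H](c2ccc(OCc3ccccc3)c(OC)c2)[C@H]1CO | intermediate
18 | (7R,8S,7′R,8′R) triol: C7–OH, C8–OH, C9′–OH, ring B intact | COc1cc(ccc1OCc1ccccc1)[C@@H](O)[C@@]1(O)CO[C@@H](c2ccc(OCc3ccccc3)c(OC)c2)[C@H]1CO | intermediate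
19 | C9′ methanesulfonate of 18 | COc1cc(ccc1OCc1ccccc1)[C@@H](O)[C@@]1(O)CO[C@@H](c2ccc(OCc3ccccc3)c(OC)c2)[C@H]1COS(C)(=O)=O | intermediate (not isolated)
20 | (7R,8S,7′R,8′R)-4,4′-bis(benzyloxy)-3,3′-dimethoxy-7,9′:7′,9-diepoxylignan-8-ol | COc1cc([C@H]2OC[C@@H]3[C@H](c4ccc(OCc5ccccc5)c(OC)c4)OC[C@]23O)ccc1OCc1ccccc1 | intermediate
21 | (7R,8S,7′R,8′R)-3,3′-dimethoxy-7,9′:7′,9-diepoxylignane-4,4′,8-triol | COc1cc([C@H]2OC[C@@H]3[C@H](c4ccc(O)c(OC)c4)OC[C@]23O)ccc1O | target

**Count.** Total steps: 13. Longest linear sequence: 12 (steps 1–4 and 6–13; step 5 is a one-step side branch).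

**Steps most likely to fail**

Step 9. The carbenoid may be diverted from 1,5 C–H insertion into addition to the electron-rich aryl ring of the ether arm or into 1,2-migration of a C8 substituent, or the endo preference at C7′ may erode. The fallback makes the C8′–C7′ bond by an aldol reaction and closes ring B by substitution at C9. It sets out from lactone diol 9, whose two hydroxyls are silylated (TBSOTf, 2,6-lutidine) to give the bis-silyl ether F1. The lithium enolate of F1 (LiHMDS, THF, −78 °C) is added to aldehyde 1, the electrophile expected to enter anti to the C7 aryl and the C8 silyloxy group, to give the (7′R) aldol adduct F2; its C7′ epimer would be separated and recycled by oxidation and re-reduction. Buffered HF·pyridine removes the primary silyl ether to give the diol F3. Mitsunobu cyclodehydration (PPh3, DIAD) activates the primary C9 hydroxyl so that O7′ closes ring B without touching C7′, and the route is rejoined at 16.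

Step 8. The lactone enolate carries a silyloxy group on the β-carbon and may expel silanolate (E1cB) to a butenolide before it is acylated. The fallback enolises with the C8 oxygen as an oxide, which cannot leave. It sets out from tertiary alcohol 12: LiHMDS (2.2 equiv, THF, −78 °C) forms the alkoxide–enolate dianion, and direct diazo transfer from 4-nitrobenzenesulfonyl azide gives the diazo hydroxy lactone F4. Silylation of F4 with TBSOTf and 2,6-lutidine at −78 °C, conditions that diazo esters tolerate, returns to the route at 15.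

Step 4. The electron-rich benzylic epoxide may be opened by external nucleophiles (isopropanol, hydroperoxide, tartrate) under titanium Lewis acidity before the amide oxygen engages, and an ionised pathway may erode the inversion at C7. The fallback avoids Lewis acid and uses a carboxylate as the internal nucleophile. It sets out from lactone 5, which is epoxidised by Shi epoxidation with the enantiomer of the fructose-derived ketone (made from L-sorbose), Oxone and K2CO3 buffer at 0 °C; by analogy with trans-β-methylstyrene this should give the (7S,8S) spiro-epoxy lactone F5. Saponification (LiOH, THF–H2O, 0 °C) gives the epoxy hydroxy acid F6, and acidification to pH 3 lets the carboxylic acid open the epoxide at C7 with inversion, returning to the route at 9.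

**Further compounds**
F1 | step 9 | (4S,5R)-5-(4-benzyloxy-3-methoxyphenyl)-4-(tert-butyldimethylsilyloxy)-4-[(tert-butyldimethylsilyloxy)methyl]dihydrofuran-2(3H)-one | COc1cc(ccc1OCc1ccccc1)[C@H]2OC(=O)C[C@]2(O[Si](C)(C)C(C)(C)C)CO[Si](C)(C)C(C)(C)C
F2 | step 9 | (7R,8S,7′R,8′R) aldol adduct of F1 with 1: C8′ bears CH(OH)Ar cis to C9 | COc1cc(ccc1OCc1ccccc1)[C@H]2OC(=O)[C@H]([C@H](c3ccc(OCc4ccccc4)c(OC)c3)O)[C@]2(O[Si](C)(C)C(C)(C)C)CO[Si](C)(C)C(C)(C)C
F3 | step 9 | C9 primary alcohol obtained from F2 (C7′–OH and C9–OH free, C8 OTBS) | COc1cc(ccc1OCc1ccccc1)[C@H]2OC(=O)[C@H]([C@H](c3ccc(OCc4ccccc4)c(OC)c3)O)[C@]2(O[Si](C)(C)C(C)(C)C)CO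
F4 | step 8 | (4S,5R)-5-(4-benzyloxy-3-methoxyphenyl)-4-{[(4-benzyloxy-3-methoxyphenyl)methoxy]methyl}-3-diazo-4-hydroxydihydrofuran-2(3H)-one | COc1cc(ccc1OCc1ccccc1)[C@H]2OC(=O)C(=[N+]=[N-])[C@]2(O)COCc1ccc(OCc3ccccc3)c(OC)c1
F5 | step 4 | (2S,3S)-2-(4-benzyloxy-3-methoxyphenyl)-1,5-dioxaspiro[2.4]heptan-6-one (the 7S,8S epoxide of 5) | O=C1C[C@@]2(CO1)O[C@H]2c1ccc(OCc2ccccc2)c(OC)c1
F6 | step 4 | 2-[(2S,3S)-3-(4-benzyloxy-3-methoxyphenyl)-2-(hydroxymethyl)oxiran-2-yl]acetic acid | OC(=O)C[C@@]1(CO)O[C@H]1c1ccc(OCc2ccccc2)c(OC)c1
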